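The amount of solid substrate you charge is held against how much of it the solution can take up, and against how fast it goes in.

| flask | solid substrate | remark | time |
|---|---|---|---|
| birch | 0.40 M | run made earlier |  |
| larch | 1.6 M | run made earlier |  |
| flask | 0.79 M |  | 6.0 min |

- birch (time / min: target / %, starting material / %): 0.333: 10.9, 83.2; 1.00: 13.4, 77.5; 1.50: 13.2, 77.3; 2.50: 13.2, 77.2; 4.00: 12.8, 77.6; 5.00: 12.7, 76.4; 6.00: 13.2, 77.1
- larch (time / min: target / %, starting material / %): 0.500: 4.3, 35.2; 0.667: 5.9, 39.7; 1.00: 6.8, 43.6; 1.50: 8.0, 47.1; 2.50: 8.2, 47.5; 4.00: 8.3, 47.8; 6.00: 8.1, 48.2

(standard deviation of a reading: 0.3 percentage points)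

* amount of target at 6.0 min, in percent of the solid substrate charged
* concentration of starting material in solution at 6.0 min, in percent of saturation

- solid, in amounts per volume of the solution: solid substrate
- at the start none of the solid substrate is in solution
- starting material is what solid substrate becomes in solution
- starting material means what is dissolved; the solid is not counted in it

The larch run levels off at 0.765 M of starting material, which I take as saturation. In the birch run, where I take the solid to be gone, starting material is 77.1% of what was charged. If that share holds, a saturated solution has taken up

C = 0.765 M / 77.1% = 0.992 M.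

Call C the holding capacity: the charge that just brings the solution to saturation.

I assume the dissolving rate is proportional to what the solution can still take. In the larch run, the gap to the plateau shrinks from 13 percentage points at 0.500 min to 4.2 points at 1.00 min, so

k = 2.20 /min.

This flask therefore starts at kC = 2.18 M/min. Filling slows it, and at the last grain the rate is 0.204 of that start. Unslowed, dissolving takes 0.362 min; slowed, it takes

t = ln(C/(C − 0.79 M))/k = 0.724 min,

twice the unslowed time, and short against 6.0 min. The charge lies below C, so I reckon 13.2% of target, as in the birch run, and 79.6% of saturation.

The forecast says 13% and 78%, a lower saturation than mine, holding that “Flask at 0.79 M should dissolve fully”.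

This flask gives 13.0% of target and 78.2% of saturation, against my 79.6%.

    starting material ⇌ target (K = 0.170, k = 0.0160 /s)
    target ⇌ isomer of the product (K = 0.680, k = 0.00400 /s)
    isomer of the product ⇌ starting material (k = 0.0550 /s)
    solid substrate ⇌ starting material, rate k4*(cs4 - [starting material]) while solid is left; crystals form when [starting material] > cs4 (solubility = 0.770 M, k = 0.0560 /s)
    2 starting material → homo dimer (k = 6.30 × 10⁻⁵ /M/s)

In this flask solid substrate stood at 5.81% at 0.600 min and 0% at 3.00 min, and by 6.00 min homo dimer had reached 2.02% beside 8.82% of isomer of the product. The neighbour flask with 2.0 M lies above C: the reckoning leaves 50.4% solid, and that flask holds 49.4% solid at 6.00 min, with target at 6.53%.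

The earlier runs and the new flask were computed from invented constants.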